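The pyran ring is cut between C3 and C4. Both carbons are drawn back to aldehydes: C4 to the formyl group on C4a of the benzoate ring, C3 to an aldehyde on the fully substituted C2, which carries O1, the methyl group and the homogeranyl chain and, having no hydrogen, can neither enolise nor epimerise. A chiral triazolylidene converts the aryl aldehyde into an acyl anion equivalent that adds to the C3 aldehyde, so a single operation forms C3–C4, closes the pyranone ring and sets C3. The precursor is an (R)-configured tertiary alkyl aryl ether dialdehyde, assembled by asymmetric epoxidation, hydride opening and SNAr etherification.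

Key step: step 8

Remark: chroman numbering (O1, C2, C3, C4, C4a to C8a) is used for all intermediates. The spatial arrangement at C2 and C3 is the same throughout, although the descriptor changes where priorities change (PMB-protected epoxide, ketol). The epoxidation is assumed to follow the usual rule that L-(+)-tartrate gives the (2S) series, so D-(−)-tartrate is specified for the (R)-epoxide.

Step 1
Reactants: 1 2-methylprop-2-en-1-ol (methallyl alcohol); 2 geranyl bromide
Product: 4 (5E)-6,10-dimethyl-2-methylideneundeca-5,9-dien-1-ol, via dilithiated methallyl alcohol 3 (not isolated)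
Conditions: n-BuLi (2.2 equiv), TMEDA, Et2O–hexane, 0 °C to rt; then 2, THF, −78 °C to rt; H2O
Reagents that add atoms: none
Why: Double deprotonation (O–H, then allylic C–H) gives an alkoxide-bearing allyllithium with two equivalent termini, and its SN2 alkylation by the primary allylic bromide (allylic dianion alkylation) should attach the homogeranyl chain without touching the E-alkene.

Step 2
Reactants: 4 (5E)-6,10-dimethyl-2-methylideneundeca-5,9-dien-1-ol
Product: 5 [(2R)-2-[(3E)-4,8-dimethylnona-3,7-dien-1-yl]oxiran-2-yl]methanol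
Conditions: Ti(OiPr)4 (10 mol%), D-(−)-diethyl tartrate (12 mol%), t-BuOOH (in decane), 4 Å molecular sieves, CH2Cl2, −20 °C
Reagents that add atoms: tert-butyl hydroperoxide, CC(C)(C)OO
Why: In the Sharpless asymmetric epoxidation the titanium tartrate binds the allylic alkoxide and should oxidise only the 1,1-disubstituted alkene, leaving both remote trisubstituted alkenes alone, with D-(−)-tartrate setting the future C2 as (R).

Step 3
Reactants: 5 [(2R)-2-[(3E)-4,8-dimethylnona-3,7-dien-1-yl]oxiran-2-yl]methanol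
Product: 7 (2S)-2-[(3E)-4,8-dimethylnona-3,7-dien-1-yl]-2-{[(4-methoxyphenyl)methoxy]methyl}oxirane, via sodium alkoxide of the epoxy alcohol 6 (not isolated)
Conditions: NaH, THF, 0 °C; then 4-MeOC6H4CH2Cl, n-Bu4NI (cat.), 0 °C to rt
Reagents that add atoms: 4-methoxybenzyl chloride, COc1ccc(CCl)cc1
Why: Williamson etherification of the only hydroxyl installs a benzyl-type ether that, unlike a silyl ether, cannot migrate to the neighbouring tertiary alkoxide generated in step 5, and any Payne rearrangement of this 2,2-disubstituted glycidol is degenerate, so the configuration should be retained.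

Step 4
Reactants: 7 (2S)-2-[(3E)-4,8-dimethylnona-3,7-dien-1-yl]-2-{[(4-methoxyphenyl)methoxy]methyl}oxirane
Product: 8 (2R,5E)-1-[(4-methoxyphenyl)methoxy]-2,6,10-trimethylundeca-5,9-dien-2-ol
Conditions: LiAlH4, THF, 0 °C to rt; H2O, aq NaOH work-up
Reagents that add atoms: none
Why: Hydride opens the 2,2-disubstituted epoxide by SN2 attack at the unhindered CH2 terminus (LiAlH4 epoxide reduction), which becomes the C2 methyl group while the tertiary C–O bond and its configuration stay intact.

Step 5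
Reactants: 8 (2R,5E)-1-[(4-methoxyphenyl)methoxy]-2,6,10-trimethylundeca-5,9-dien-2-ol; 9 methyl 4-fluoro-3-formylbenzoate
Product: 11 methyl 3-formyl-4-{[(2R,5E)-1-[(4-methoxyphenyl)methoxy]-2,6,10-trimethylundeca-5,9-dien-2-yl]oxy}benzoate, via potassium tertiary alkoxide 10 (not isolated)
Conditions: KN(SiMe3)2 (1.0 equiv), THF, −78 to 0 °C; then 9, THF, 0 °C to rt
Reagents that add atoms: none
Why: SNAr by addition–elimination should succeed because the fluoride is activated by the ortho formyl and para ester groups, while the tertiary alkoxide has no α-hydrogen to transfer to the aldehyde and adds to it only reversibly; the stereocentre is not involved.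

Step 6
Reactants: 11 methyl 3-formyl-4-{[(2R,5E)-1-[(4-methoxyphenyl)methoxy]-2,6,10-trimethylundeca-5,9-dien-2-yl]oxy}benzoate
Product: 12 methyl 3-formyl-4-{[(2R,5E)-1-hydroxy-2,6,10-trimethylundeca-5,9-dien-2-yl]oxy}benzoate
Conditions: DDQ, CH2Cl2–aqueous pH 7 phosphate buffer, 0 °C
Reagents that add atoms: none
Why: Oxidative PMB cleavage by DDQ (electron transfer from the anisyl ring, oxocarbenium ion, hydrolysis) under buffered conditions should spare the trisubstituted alkenes, the aryl aldehyde, the ester and the acid-sensitive tertiary aryl ether.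

Step 7
Reactants: 12 methyl 3-formyl-4-{[(2R,5E)-1-hydroxy-2,6,10-trimethylundeca-5,9-dien-2-yl]oxy}benzoate
Product: 13 methyl 3-formyl-4-{[(2R,5E)-2,6,10-trimethyl-1-oxoundeca-5,9-dien-2-yl]oxy}benzoate
Conditions: Dess–Martin periodinane, pyridine, CH2Cl2, 0 °C to rt
Reagents that add atoms: none
Why: Dess–Martin oxidation of the primary alcohol under pyridine buffering should stop at the aldehyde, which cannot epimerise because its α-carbon (the future C2) is fully substituted.

Step 8
Reactants: 13 methyl 3-formyl-4-{[(2R,5E)-2,6,10-trimethyl-1-oxoundeca-5,9-dien-2-yl]oxy}benzoate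
Product: 14 methyl (2R,3S)-2-[(3E)-4,8-dimethylnona-3,7-dien-1-yl]-3-hydroxy-2-methyl-4-oxo-3,4-dihydro-2H-chromene-6-carboxylate
Conditions: (5aS,10bR)-2-(pentafluorophenyl)-5a,10b-dihydro-4H,6H-indeno[2,1-b][1,2,4]triazolo[4,3-d][1,4]oxazin-2-ium tetrafluoroborate (10 mol%), Et3N (10 mol%), toluene (0.01 M), rt, short contact; AcOH quench
Reagents that add atoms: none
Why: This is an intramolecular crossed benzoin reaction under N-heterocyclic carbene catalysis, the reaction type that turns 2-formylaryl ethers of α-oxy carbonyl compounds into 3-hydroxychroman-4-ones: the triazolylidene adds to the aryl aldehyde, proton transfer gives the enaminol (acyl anion equivalent at C4), this attacks the C3 aldehyde, and collapse of the adduct releases the carbene and the C4 ketone. The C3–C4 bond and the pyranone ring form in a 6-exo-trig closure. The new C3 centre is set by the catalyst, whose fused aminoindanol backbone has to steer the enaminol to the Re face of the C3 carbonyl (hydroxyl trans to the C2 methyl, (3S) in the ketol only because C4 outranks C2); the methyl/homogeranyl difference at C2 is too small to help, so the antipodal salt is the direct replacement if the sense proves opposite. The step needs chemoselectivity in the choice of donor, and the substrate supplies it: the C3 aldehyde is neopentyl-like and is attacked only slowly by the bulky carbene, which also avoids carbene-triggered expulsion of the aryloxide from C2, yet as an α-aryloxy aldehyde without α-hydrogen it remains a good, non-enolisable acceptor. High dilution suppresses intermolecular coupling, and the weak base with an acidic quench limits enediol equilibration and aryloxide elimination in the ketol, while C2 cannot epimerise.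

Step 9
Reactants: 14 methyl (2R,3S)-2-[(3E)-4,8-dimethylnona-3,7-dien-1-yl]-3-hydroxy-2-methyl-4-oxo-3,4-dihydro-2H-chromene-6-carboxylate
Product: 15 methyl (2R,3R,4RS)-2-[(3E)-4,8-dimethylnona-3,7-dien-1-yl]-3,4-dihydroxy-2-methyl-3,4-dihydro-2H-chromene-6-carboxylate
Conditions: NaBH4, CeCl3·7H2O, MeOH–THF, −40 °C
Reagents that add atoms: none
Why: Luche-type borohydride reduction of the aryl ketone is fast and only weakly basic, so the base-sensitive ketol should be removed before C3 can epimerise, and the uncontrolled C4 carbinol centre does not matter because step 11 erases it.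

Step 10
Reactants: 15 methyl (2R,3R,4RS)-2-[(3E)-4,8-dimethylnona-3,7-dien-1-yl]-3,4-dihydroxy-2-methyl-3,4-dihydro-2H-chromene-6-carboxylate
Product: 16 3,4-cyclic thionocarbonate of 15 (C3–O–C(=S)–O–C4 five-membered ring; 2R,3R, both C4 epimers)
Conditions: 1,1'-thiocarbonyldiimidazole, DMAP (cat.), toluene, 70 °C
Reagents that add atoms: 1,1'-thiocarbonyldiimidazole, S=C(n1ccnc1)n1ccnc1
Why: Double acyl transfer from thiocarbonyldiimidazole should tie either diol epimer into the cyclic thionocarbonate, which activates the benzylic oxygen for radical removal without a protecting group and leaves C3 untouched.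

Step 11
Reactants: 16 3,4-cyclic thionocarbonate of 15
Product: 18 (2R,3R)-2-[(3E)-4,8-dimethylnona-3,7-dien-1-yl]-3-hydroxy-2-methyl-3,4-dihydro-2H-chromene-6-carboxylic acid, via S-tributylstannyl thiocarbonate 17 (not isolated)
Conditions: Bu3SnH (2 equiv, 0.2 M), AIBN (cat.), toluene, 85 °C; then LiOH, THF–MeOH–H2O, rt; 1 M HCl to pH 3 at 0 °C
Reagents that add atoms: lithium hydroxide, [Li+].[OH-]
Why: In this Barton-type deoxygenation of a cyclic thionocarbonate the tin radical adds to sulfur and the adduct should fragment at C4–O, the only scission that gives a benzylic radical, which concentrated tin hydride reduces before it can add to the remote alkene, after which LiOH hydrolyses the C3 thiocarbonate and the methyl ester together without touching C2 or C3.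

Compound list
1 | 2-methylprop-2-en-1-ol (methallyl alcohol) | C=C(C)CO | starting material
2 | geranyl bromide [(2E)-1-bromo-3,7-dimethylocta-2,6-diene] | CC(C)=CCC/C(C)=C/CBr | starting material
3 | dilithiated methallyl alcohol | [Li]CC(=C)CO[Li] | intermediate
4 | (5E)-6,10-dimethyl-2-methylideneundeca-5,9-dien-1-ol | CC(C)=CCC/C(C)=C/CCC(=C)CO | intermediate
5 | [(2R)-2-[(3E)-4,8-dimethylnona-3,7-dien-1-yl]oxiran-2-yl]methanol | CC(C)=CCC/C(C)=C/CC[C@@]1(CO)CO1 | intermediate
6 | sodium alkoxide of 5 | CC(C)=CCC/C(C)=C/CC[C@@]1(C[O-])CO1.[Na+] | intermediate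
7 | (2S)-2-[(3E)-4,8-dimethylnona-3,7-dien-1-yl]-2-{[(4-methoxyphenyl)methoxy]methyl}oxirane | CC(C)=CCC/C(C)=C/CC[C@@]1(COCc2ccc(OC)cc2)CO1 | intermediate
8 | (2R,5E)-1-[(4-methoxyphenyl)methoxy]-2,6,10-trimethylundeca-5,9-dien-2-ol | CC(C)=CCC/C(C)=C/CC[C@@](C)(O)COCc1ccc(OC)cc1 | intermediate
9 | methyl 4-fluoro-3-formylbenzoate | COC(=O)c1ccc(F)c(C=O)c1 | starting material
10 | potassium alkoxide of 8 | CC(C)=CCC/C(C)=C/CC[C@@](C)([O-])COCc1ccc(OC)cc1.[K+] | intermediate
11 | methyl 3-formyl-4-{[(2R,5E)-1-[(4-methoxyphenyl)methoxy]-2,6,10-trimethylundeca-5,9-dien-2-yl]oxy}benzoate | CC(C)=CCC/C(C)=C/CC[C@@](C)(Oc1ccc(C(=O)OC)cc1C=O)COCc1ccc(OC)cc1 | intermediate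
12 | methyl 3-formyl-4-{[(2R,5E)-1-hydroxy-2,6,10-trimethylundeca-5,9-dien-2-yl]oxy}benzoate | CC(C)=CCC/C(C)=C/CC[C@@](C)(Oc1ccc(C(=O)OC)cc1C=O)CO | intermediate
13 | methyl 3-formyl-4-{[(2R,5E)-2,6,10-trimethyl-1-oxoundeca-5,9-dien-2-yl]oxy}benzoate | CC(C)=CCC/C(C)=C/CC[C@@](C)(Oc1ccc(C(=O)OC)cc1C=O)C=O | intermediate
14 | methyl (2R,3S)-2-[(3E)-4,8-dimethylnona-3,7-dien-1-yl]-3-hydroxy-2-methyl-4-oxo-3,4-dihydro-2H-chromene-6-carboxylate | CC(C)=CCC/C(C)=C/CC[C@@]1(C)Oc2ccc(C(=O)OC)cc2C(=O)[C@H]1O | intermediate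
15 | methyl (2R,3R,4RS)-2-[(3E)-4,8-dimethylnona-3,7-dien-1-yl]-3,4-dihydroxy-2-methyl-3,4-dihydro-2H-chromene-6-carboxylate | CC(C)=CCC/C(C)=C/CC[C@@]1(C)Oc2ccc(C(=O)OC)cc2C(O)[C@H]1O | intermediate
16 | 3,4-cyclic thionocarbonate of 15 (2R,3R, C4 epimers) | CC(C)=CCC/C(C)=C/CC[C@@]1(C)Oc2ccc(C(=O)OC)cc2C2OC(=S)O[C@@H]12 | intermediate
17 | methyl (2R,3R)-2-[(3E)-4,8-dimethylnona-3,7-dien-1-yl]-2-methyl-3-{[(tributylstannylsulfanyl)carbonyl]oxy}-3,4-dihydro-2H-chromene-6-carboxylate | CC(C)=CCC/C(C)=C/CC[C@@]1(C)Oc2ccc(C(=O)OC)cc2C[C@H]1OC(=O)S[Sn](CCCC)(CCCC)CCCC | intermediate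
18 | (2R,3R)-2-[(3E)-4,8-dimethylnona-3,7-dien-1-yl]-3-hydroxy-2-methyl-3,4-dihydro-2H-chromene-6-carboxylic acid | CC(C)=CCC/C(C)=C/CC[C@@]1(C)Oc2ccc(C(=O)O)cc2C[C@H]1O | target

Total step count: 11.
Longest linear sequence: 11 steps (from 1 and 2 to 18; 9 enters at step 5).

Steps most likely to fail

Step 8. The enaminol may add to the wrong face of the C3 carbonyl, or so slowly to this hindered acceptor that intermolecular coupling, carbene-induced loss of aryloxide or base-mediated equilibration of the ketol takes over. The fallback keeps the C3–C4 disconnection but closes the bond by ketyl radical chemistry and sets C3 afterwards by reagent control. It sets out from 13 and comes back at 18.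
- Treatment of 13 with SmI2 in THF/t-BuOH at −78 °C should effect pinacol cyclisation to methyl (2R)-2-[(3E)-4,8-dimethylnona-3,7-dien-1-yl]-3,4-dihydroxy-2-methyl-3,4-dihydro-2H-chromene-6-carboxylate F1 as a mixture at C3 and C4.
- Thiocarbonyldiimidazole converts this into the cyclic thionocarbonate F2.
- Bu3SnH/AIBN followed by K2CO3 in MeOH gives methyl (2R,3RS)-2-[(3E)-4,8-dimethylnona-3,7-dien-1-yl]-3-hydroxy-2-methyl-3,4-dihydro-2H-chromene-6-carboxylate F3.
- Dess–Martin oxidation gives methyl (2R)-2-[(3E)-4,8-dimethylnona-3,7-dien-1-yl]-2-methyl-3-oxo-3,4-dihydro-2H-chromene-6-carboxylate F4.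
- Corey–Bakshi–Shibata reduction with catecholborane and (S)-1-methyl-3,3-diphenyltetrahydro-1H,3H-pyrrolo[1,2-c][1,3,2]oxazaborole in toluene at −78 °C should give the (3R)-alcohol, methyl (2R,3R)-2-[(3E)-4,8-dimethylnona-3,7-dien-1-yl]-3-hydroxy-2-methyl-3,4-dihydro-2H-chromene-6-carboxylate F5, because the catalyst tells the quaternary C2 flank from the C4 methylene flank.
- LiOH hydrolysis then gives 18.

Step 5. The hindered tertiary alkoxide may add to the formyl group and pass hydride on to a second aldehyde, or exchange with the methyl ester, faster than it displaces fluoride. The fallback removes the free carbonyl from the electrophile. It sets out from 8 (as its alkoxide 10) and 9 and comes back at 11.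
- Compound 9 is first condensed with tert-butylamine (MgSO4, CH2Cl2) to methyl 3-[(E)-(tert-butylimino)methyl]-4-fluorobenzoate F6, which keeps an ortho π-acceptor for the Meisenheimer adduct.
- Alkoxide 10 displaces the fluoride to give methyl 3-[(E)-(tert-butylimino)methyl]-4-{[(2R,5E)-1-[(4-methoxyphenyl)methoxy]-2,6,10-trimethylundeca-5,9-dien-2-yl]oxy}benzoate F7.
- Aqueous citric acid in THF hydrolyses the imine to 11.

Step 11. The stannylated thionocarbonate radical may open on the C3–O side, or the tin thiocarbonate may be released incompletely, so that the C3 oxygen is lost or stays masked. The fallback tells the two oxygens apart by protection instead of by the direction of ring scission. It sets out from 14, replaces steps 9 to 11 and comes back at 18.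
- Silylation of 14 (TBSOTf, 2,6-lutidine, CH2Cl2, −78 °C) gives methyl (2R,3S)-3-{[tert-butyl(dimethyl)silyl]oxy}-2-[(3E)-4,8-dimethylnona-3,7-dien-1-yl]-2-methyl-4-oxo-3,4-dihydro-2H-chromene-6-carboxylate F8.
- NaBH4 reduction gives the C4 alcohol, methyl (2R,3R,4RS)-3-{[tert-butyl(dimethyl)silyl]oxy}-2-[(3E)-4,8-dimethylnona-3,7-dien-1-yl]-4-hydroxy-2-methyl-3,4-dihydro-2H-chromene-6-carboxylate F9.
- O-Phenyl chlorothionoformate and DMAP in MeCN give the C4 O-phenyl thionocarbonate F10.
- Barton–McCombie reduction (Bu3SnH, AIBN, toluene, 85 °C) gives methyl (2R,3R)-3-{[tert-butyl(dimethyl)silyl]oxy}-2-[(3E)-4,8-dimethylnona-3,7-dien-1-yl]-2-methyl-3,4-dihydro-2H-chromene-6-carboxylate F11.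
- LiOH gives the corresponding acid, (2R,3R)-3-{[tert-butyl(dimethyl)silyl]oxy}-2-[(3E)-4,8-dimethylnona-3,7-dien-1-yl]-2-methyl-3,4-dihydro-2H-chromene-6-carboxylic acid F12.
- n-Bu4NF in THF removes the silyl group to give 18.

Further compounds
F1 | step 8 | methyl (2R)-2-[(3E)-4,8-dimethylnona-3,7-dien-1-yl]-3,4-dihydroxy-2-methyl-3,4-dihydro-2H-chromene-6-carboxylate (mixture at C3 and C4) | CC(C)=CCC/C(C)=C/CC[C@@]1(C)Oc2ccc(C(=O)OC)cc2C(O)C1O
F2 | step 8 | 3,4-cyclic thionocarbonate of F1 (mixture at C3 and C4) | CC(C)=CCC/C(C)=C/CC[C@@]1(C)Oc2ccc(C(=O)OC)cc2C2OC(=S)OC12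
F3 | step 8 | methyl (2R,3RS)-2-[(3E)-4,8-dimethylnona-3,7-dien-1-yl]-3-hydroxy-2-methyl-3,4-dihydro-2H-chromene-6-carboxylate | CC(C)=CCC/C(C)=C/CC[C@@]1(C)Oc2ccc(C(=O)OC)cc2CC1O
F4 | step 8 | methyl (2R)-2-[(3E)-4,8-dimethylnona-3,7-dien-1-yl]-2-methyl-3-oxo-3,4-dihydro-2H-chromene-6-carboxylate | CC(C)=CCC/C(C)=C/CC[C@@]1(C)Oc2ccc(C(=O)OC)cc2CC1=O
F5 | step 8 | methyl (2R,3R)-2-[(3E)-4,8-dimethylnona-3,7-dien-1-yl]-3-hydroxy-2-methyl-3,4-dihydro-2H-chromene-6-carboxylate | CC(C)=CCC/C(C)=C/CC[C@@]1(C)Oc2ccc(C(=O)OC)cc2C[C@H]1O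
F6 | step 5 | methyl 3-[(E)-(tert-butylimino)methyl]-4-fluorobenzoate | COC(=O)c1ccc(F)c(/C=N/C(C)(C)C)c1
F7 | step 5 | methyl 3-[(E)-(tert-butylimino)methyl]-4-{[(2R,5E)-1-[(4-methoxyphenyl)methoxy]-2,6,10-trimethylundeca-5,9-dien-2-yl]oxy}benzoate | CC(C)=CCC/C(C)=C/CC[C@@](C)(Oc1ccc(C(=O)OC)cc1/C=N/C(C)(C)C)COCc1ccc(OC)cc1
F8 | step 11 | methyl (2R,3S)-3-{[tert-butyl(dimethyl)silyl]oxy}-2-[(3E)-4,8-dimethylnona-3,7-dien-1-yl]-2-methyl-4-oxo-3,4-dihydro-2H-chromene-6-carboxylate | CC(C)=CCC/C(C)=C/CC[C@@]1(C)Oc2ccc(C(=O)OC)cc2C(=O)[C@H]1O[Si](C)(C)C(C)(C)C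
F9 | step 11 | methyl (2R,3R,4RS)-3-{[tert-butyl(dimethyl)silyl]oxy}-2-[(3E)-4,8-dimethylnona-3,7-dien-1-yl]-4-hydroxy-2-methyl-3,4-dihydro-2H-chromene-6-carboxylate | CC(C)=CCC/C(C)=C/CC[C@@]1(C)Oc2ccc(C(=O)OC)cc2C(O)[C@H]1O[Si](C)(C)C(C)(C)C
F10 | step 11 | C4 O-phenyl thionocarbonate of F9 | CC(C)=CCC/C(C)=C/CC[C@@]1(C)Oc2ccc(C(=O)OC)cc2C(OC(=S)Oc2ccccc2)[C@H]1O[Si](C)(C)C(C)(C)C
F11 | step 11 | methyl (2R,3R)-3-{[tert-butyl(dimethyl)silyl]oxy}-2-[(3E)-4,8-dimethylnona-3,7-dien-1-yl]-2-methyl-3,4-dihydro-2H-chromene-6-carboxylate | CC(C)=CCC/C(C)=C/CC[C@@]1(C)Oc2ccc(C(=O)OC)cc2C[C@H]1O[Si](C)(C)C(C)(C)C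
F12 | step 11 | (2R,3R)-3-{[tert-butyl(dimethyl)silyl]oxy}-2-[(3E)-4,8-dimethylnona-3,7-dien-1-yl]-2-methyl-3,4-dihydro-2H-chromene-6-carboxylic acid | CC(C)=CCC/C(C)=C/CC[C@@]1(C)Oc2ccc(C(=O)O)cc2C[C@H]1O[Si](C)(C)C(C)(C)C
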